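**Retrosynthetic overview**

1. Target, with cembrane numbering (C1 carries the 2-acetoxyprop-2-yl group; methyls on C4, C8, C12): (1R,3Z,7S,8R,10S,11E)-7,8-epoxycembra-3,11-diene-10,15-diyl diacetate. The last C–C bond made is C5–C6, closed as C5=C6 by ring-closing metathesis of an open-chain precursor with a (Z)-2-methyl-1,3-diene terminus (C3=C4(Me)–C5H=CH2) and a vinyl oxirane terminus (CH2=C6H–C7), then saturated with diimide.
2. Feature used: C5 and C6 are the two neighbouring ring methylenes between olefinic C4 and oxirane carbon C7. Written as C5=C6 they are the only disubstituted olefin of the 14-membered ring (C3=C4 and C11=C12 are trisubstituted), so two vinyl groups can be joined and the new olefin alone reduced.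
3. The cis-7,8-oxirane and C10 are made on a temporary dihydropyranone ring (O–C6(=O)–C7=C8(Me)–C9–C10; ring oxygen = C10 acetate oxygen) from an asymmetric vinylogous aldol–lactonisation. The ring holds C7=C8 cis and directs epoxidation anti to the C10 side chain; DIBAL-H and Wittig methylenation then open it.
4. C1 with its oxygenated isopropyl group, the C3 aldehyde and the C12 methyl ketone come from ozonolytic cleavage of the ring olefin of (R)-α-terpineol. C3=C4 (Z) is set by Stork–Zhao iodo-olefination and Stille vinylation, C11=C12 (E) by Horner–Wadsworth–Emmons olefination.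
5. Order of ring formation: dihydropyranone (temporary), oxirane, dihydropyranone opened, 14-membered carbocycle last.

Key step: step 14

Assumption: (R)-(+)-α-terpineol of high enantiomeric purity is taken as the commercial starting material.
Assumption: the (S)-Tol-BINAP copper fluoride catalyst is taken to direct the dienolate to the Si face of the enal; should the sense be the opposite, the (R)-ligand is used.

**Route**

Step 1
Reactants: 1 (R)-(+)-α-terpineol
Product: 2 triethylsilyl ether of (R)-α-terpineol
Conditions: Et3SiOTf, 2,6-lutidine, CH2Cl2, −78 to 0 °C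
Reagents that add atoms: triethylsilyl trifluoromethanesulfonate, CC[Si](CC)(CC)OS(=O)(=O)C(F)(F)F
Why: The reactive silyl triflate silylates the hindered tertiary alcohol (silyl ether formation), masking the C15 hydroxyl against the ylide, hydride and enolate reagents that follow; the stereocentre is not touched.

Step 2
Reactants: 2 triethylsilyl ether of (R)-α-terpineol
Product: 4 (3R)-6-oxo-3-[2-(triethylsilyloxy)propan-2-yl]heptanal, via secondary ozonide 3 (not isolated)
Conditions: O3, CH2Cl2, −78 °C; then PPh3, −78 °C to rt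
Reagents that add atoms: ozone, [O-][O+]=O
Why: Ozonolysis with reductive work-up cleaves the only olefin, the ring C=C of the terpene, so the cyclohexene is remodelled into an acyclic chain with the C3 aldehyde and the C12 methyl ketone while the C1 stereocentre (R) is carried over unchanged.

Step 3
Reactants: 4 (3R)-6-oxo-3-[2-(triethylsilyloxy)propan-2-yl]heptanal
Product: 5 (5R,7Z)-8-iodo-5-[2-(triethylsilyloxy)propan-2-yl]non-7-en-2-one
Conditions: Ph3PEtI, n-BuLi, THF; I2, −78 °C; NaHMDS, −20 °C; then 4, −78 °C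
Reagents that add atoms: ethyltriphenylphosphonium iodide, CC[P+](c1ccccc1)(c1ccccc1)c1ccccc1.[I-]; iodine, II
Why: In this Stork–Zhao olefination the α-iodo ylide should react with the aldehyde far faster than with the methyl ketone at −78 °C, and kinetic cis-oxaphosphetane formation should give the (Z)-2-iodo-2-alkene, which fixes C2 cis to the future C5 at C3=C4.

Step 4
Reactants: 5 (5R,7Z)-8-iodo-5-[2-(triethylsilyloxy)propan-2-yl]non-7-en-2-one
Product: 6 (2E,6R,8Z)-9-iodo-N-methoxy-N,3-dimethyl-6-[2-(triethylsilyloxy)propan-2-yl]deca-2,8-dienamide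
Conditions: (EtO)2P(O)CH2C(O)N(OMe)Me, NaH, THF, 0 °C to rt
Reagents that add atoms: diethyl [2-[methoxy(methyl)amino]-2-oxoethyl]phosphonate, CCOP(=O)(CC(=O)N(C)OC)OCC
Why: Horner–Wadsworth–Emmons olefination of the methyl ketone should favour the (E)-enamide (C10 trans to C13) because the intermediates equilibrate before elimination; the minor Z isomer should be removable by chromatography.

Step 5
Reactants: 6 (2E,6R,8Z)-9-iodo-N-methoxy-N,3-dimethyl-6-[2-(triethylsilyloxy)propan-2-yl]deca-2,8-dienamide
Product: 7 (2E,6R,8Z)-9-iodo-3-methyl-6-[2-(triethylsilyloxy)propan-2-yl]deca-2,8-dienal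
Conditions: DIBAL-H, THF, −78 °C; aq Rochelle salt
Reagents that add atoms: none
Why: DIBAL-H reduces the N-methoxy-N-methylamide to a chelated aluminium hemiaminal that releases the enal only on work-up (Weinreb amide reduction), so over-reduction is avoided and the vinyl iodide and silyl ether should survive.

Step 6
Reactants: 7 (2E,6R,8Z)-9-iodo-3-methyl-6-[2-(triethylsilyloxy)propan-2-yl]deca-2,8-dienal
Product: 8 (2E,6R,8Z)-3,9-dimethyl-6-[2-(triethylsilyloxy)propan-2-yl]undeca-2,8,10-trienal
Conditions: Bu3SnCH=CH2, Pd2(dba)3 (cat.), AsPh3, CuI (cat.), DMF, rt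
Reagents that add atoms: tributyl(vinyl)stannane, C=C[Sn](CCCC)(CCCC)CCCC
Why: Stille coupling of the vinyl iodide proceeds with retention of olefin geometry and gives the (Z)-2-methyl-1,3-diene terminus that contains C5; it is run before any allylic ester exists in the molecule, so palladium cannot ionise one.

Step 7
Reactants: 9 methyl 3-methylbut-2-enoate
Product: 10 1-methoxy-3-methyl-1-(trimethylsilyloxy)buta-1,3-diene
Conditions: LDA, THF, −78 °C; Me3SiCl, −78 °C to rt
Reagents that add atoms: chlorotrimethylsilane, C[Si](C)(C)Cl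
Why: LDA removes a γ-proton of the senecioate and O-silylation of the extended enolate gives the silyl dienol ether (silyl ketene acetal formation).

Step 8
Reactants: 8 (2E,6R,8Z)-3,9-dimethyl-6-[2-(triethylsilyloxy)propan-2-yl]undeca-2,8,10-trienal; 10 1-methoxy-3-methyl-1-(trimethylsilyloxy)buta-1,3-diene
Product: 12 (6S)-4-methyl-6-[(1E,5R,7Z)-2,8-dimethyl-5-[2-(triethylsilyloxy)propan-2-yl]deca-1,7,9-trien-1-yl]-5,6-dihydro-2H-pyran-2-one, via silyl aldol ester 11 (not isolated)
Conditions: Cu(OTf)2 (10 mol%), (S)-Tol-BINAP (11 mol%), Bu4N[Ph3SiF2] (20 mol%), THF, −78 °C to rt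
Reagents that add atoms: none
Why: In this catalytic asymmetric vinylogous Mukaiyama aldol reaction the copper dienolate should add through its γ-carbon to the Si face of the enal under ligand control, which sets C10 (S), and the δ-oxy (Z)-enoate should lactonise in the flask to the six-membered template ring in which C7=C8 is necessarily cis.

Step 9
Reactants: 12 the (6S)-dihydropyranone
Product: 13 (1R,4S,6R)-6-methyl-4-[(1E,5R,7Z)-2,8-dimethyl-5-[2-(triethylsilyloxy)propan-2-yl]deca-1,7,9-trien-1-yl]-3,7-dioxabicyclo[4.1.0]heptan-2-one (oxirane trans to the side chain)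
Conditions: 30% aq H2O2, NaOH (cat.), MeOH, 0 °C, pH 8 to 9
Reagents that add atoms: hydrogen peroxide, OO
Why: Weitz–Scheffer epoxidation touches only the electron-poor lactone olefin, and attack of hydroperoxide anti to the pseudo-equatorial C10 side chain of the half-chair should place the cis-oxirane trans to that side chain, which sets C7 and C8 in the relative sense of the target (7S,8R with 10S).

Step 10
Reactants: 13 the epoxy lactone
Product: 14 the corresponding lactol (3,7-dioxabicyclo[4.1.0]heptan-2-ol; anomer mixture)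
Conditions: DIBAL-H (1.1 equiv), CH2Cl2, −78 °C; aq Rochelle salt
Reagents that add atoms: none
Why: At −78 °C DIBAL-H reduction of the lactone should stop at the aluminium hemiacetal and give the lactol on work-up, without opening the oxirane.

Step 11
Reactants: 14 the epoxy lactol
Product: 16 (2S,3E,7R,9Z)-4,10-dimethyl-1-[(2R,3S)-2-methyl-3-vinyloxiran-2-yl]-7-[2-(triethylsilyloxy)propan-2-yl]dodeca-3,9,11-trien-2-ol, via epoxy aldehyde 15 (not isolated)
Conditions: Ph3PCH3Br, KOtBu, THF, 0 °C to rt
Reagents that add atoms: methyltriphenylphosphonium bromide, C[P+](c1ccccc1)(c1ccccc1)c1ccccc1.[Br-]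
Why: The lactol is in equilibrium with the open α,β-epoxy aldehyde, which is trapped by Wittig methylenation; the template ring is thereby cleaved, the C10 hydroxyl is released and C6 becomes the terminal vinyl group on the oxirane, the epoxide carbon C7 having no enolisation pathway by which to epimerise.

Step 12
Reactants: 16 the vinyl oxirane alcohol
Product: 17 the C10,C15-diol (triethylsilyl group removed)
Conditions: Bu4NF, THF, rt to 40 °C
Reagents that add atoms: none
Why: Fluoride cleaves the tertiary triethylsilyl ether under mildly basic conditions that should leave the vinyl oxirane and the diene intact (desilylation).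

Step 13
Reactants: 17 the C10,C15-diol
Product: 18 the C10,C15-diacetate (open-chain metathesis precursor)
Conditions: Ac2O, DMAP, Et3N, CH2Cl2, rt to 40 °C
Reagents that add atoms: acetic anhydride, CC(=O)OC(C)=O
Why: DMAP-catalysed acetylation should esterify the secondary allylic C10 hydroxyl quickly and the tertiary C15 hydroxyl on prolonged reaction, so both acetates of the target are in place before ring closure (nucleophilic acyl-transfer catalysis).

Step 14
Reactants: 18 the open-chain diacetate
Product: 19 (1R,3Z,7S,8R,10S,11E)-7,8-epoxycembra-3,5,11-triene-10,15-diyl diacetate (C5=C6 geometry not controlled)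
Conditions: second-generation Grubbs catalyst (H2IMes)(PCy3)Cl2Ru=CHPh (10 mol%), CH2Cl2, 1 mM, 40 °C, slow addition of 18
Reagents that add atoms: none
Why: This is ring-closing olefin metathesis by the Chauvin mechanism: the ruthenium benzylidene exchanges onto one of the two monosubstituted vinyl groups, the new alkylidene forms a ruthenacyclobutane with the other vinyl group, and cycloreversion expels ethylene and closes C5=C6. The closest known reaction type is macrocyclising metathesis between a 1,3-diene terminus and an allylically oxygenated vinyl group, which gives a ring-embedded conjugated diene that is afterwards saturated at its disubstituted olefin. The only ring closed is the 14-membered carbocycle, by union of C5 (diene terminus on C4) with C6 (vinyl carbon on oxirane carbon C7). No stereocentre is created and the geometry of the new olefin is immaterial because it is reduced in the next step. The selectivity needed is reaction at the two terminal olefins only, which the trisubstitution of C3=C4 and C11=C12 secures, and ring closure over oligomerisation, which millimolar dilution and the two cis turn elements (C3=C4 and the cis-oxirane) should favour.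

Step 15
Reactants: 19 the macrocyclic 3,5,11-triene
Product: 20 (1R,3Z,7S,8R,10S,11E)-7,8-epoxycembra-3,11-diene-10,15-diyl diacetate (target)
Conditions: 2-nitrobenzenesulfonyl hydrazide, Et3N, CH2Cl2, rt
Reagents that add atoms: none
Why: Diimide generated from the sulfonyl hydrazide transfers two hydrogens in a concerted syn fashion and reacts fastest with the least substituted olefin, so the disubstituted C5=C6 bond should be saturated while the trisubstituted C3=C4 and C11=C12 olefins, the oxirane and the acetates remain (diimide reduction).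

**Compound list**

1 | (R)-(+)-α-terpineol | CC1=CC[C@@H](CC1)C(C)(C)O | starting material
2 | triethylsilyl ether of (R)-α-terpineol | CC1=CC[C@@H](CC1)C(C)(C)O[Si](CC)(CC)CC | intermediate
3 | secondary ozonide of 2 (diastereomer mixture, not isolated) | CC12CC[C@@H](C(C)(C)O[Si](CC)(CC)CC)CC(O1)OO2 | intermediate
4 | (3R)-6-oxo-3-[2-(triethylsilyloxy)propan-2-yl]heptanal | CC(=O)CC[C@@H](C(C)(C)O[Si](CC)(CC)CC)CC=O | intermediate
5 | (5R,7Z)-8-iodo-5-[2-(triethylsilyloxy)propan-2-yl]non-7-en-2-one | CC(=O)CC[C@@H](C(C)(C)O[Si](CC)(CC)CC)C/C=C(/C)I | intermediate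
6 | (2E,6R,8Z)-9-iodo-N-methoxy-N,3-dimethyl-6-[2-(triethylsilyloxy)propan-2-yl]deca-2,8-dienamide | CON(C)C(=O)/C=C(\C)CC[C@@H](C(C)(C)O[Si](CC)(CC)CC)C/C=C(/C)I | intermediate
7 | (2E,6R,8Z)-9-iodo-3-methyl-6-[2-(triethylsilyloxy)propan-2-yl]deca-2,8-dienal | O=C/C=C(\C)CC[C@@H](C(C)(C)O[Si](CC)(CC)CC)C/C=C(/C)I | intermediate
8 | (2E,6R,8Z)-3,9-dimethyl-6-[2-(triethylsilyloxy)propan-2-yl]undeca-2,8,10-trienal | O=C/C=C(\C)CC[C@@H](C(C)(C)O[Si](CC)(CC)CC)C/C=C(/C)C=C | intermediate
9 | methyl 3-methylbut-2-enoate | COC(=O)C=C(C)C | starting material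
10 | 1-methoxy-3-methyl-1-(trimethylsilyloxy)buta-1,3-diene | C=C(C)C=C(OC)O[Si](C)(C)C | intermediate
11 | methyl (2Z,5S,6E,10R,12Z)-3,7,13-trimethyl-10-[2-(triethylsilyloxy)propan-2-yl]-5-(trimethylsilyloxy)pentadeca-2,6,12,14-tetraenoate (not isolated) | COC(=O)/C=C(/C)C[C@H](O[Si](C)(C)C)/C=C(\C)CC[C@@H](C(C)(C)O[Si](CC)(CC)CC)C/C=C(/C)C=C | intermediate
12 | (6S)-4-methyl-6-[(1E,5R,7Z)-2,8-dimethyl-5-[2-(triethylsilyloxy)propan-2-yl]deca-1,7,9-trien-1-yl]-5,6-dihydro-2H-pyran-2-one | CC1=CC(=O)O[C@@H](C1)/C=C(\C)CC[C@@H](C(C)(C)O[Si](CC)(CC)CC)C/C=C(/C)C=C | intermediate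
13 | (1R,4S,6R)-epoxy lactone, 6-methyl-4-(side chain as in 12)-3,7-dioxabicyclo[4.1.0]heptan-2-one, oxirane trans to the side chain | O=C1[C@@H]2O[C@]2(C)C[C@H](O1)/C=C(\C)CC[C@@H](C(C)(C)O[Si](CC)(CC)CC)C/C=C(/C)C=C | intermediate
14 | epoxy lactol from 13 (anomer mixture) | OC1[C@@H]2O[C@]2(C)C[C@H](O1)/C=C(\C)CC[C@@H](C(C)(C)O[Si](CC)(CC)CC)C/C=C(/C)C=C | intermediate
15 | (2R,3R)-3-[(2S,3E,7R,9Z)-2-hydroxy-4,10-dimethyl-7-[2-(triethylsilyloxy)propan-2-yl]dodeca-3,9,11-trien-1-yl]-3-methyloxirane-2-carbaldehyde (open form of 14, not isolated) | O=C[C@@H]1O[C@]1(C)C[C@H](O)/C=C(\C)CC[C@@H](C(C)(C)O[Si](CC)(CC)CC)C/C=C(/C)C=C | intermediate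
16 | (2S,3E,7R,9Z)-4,10-dimethyl-1-[(2R,3S)-2-methyl-3-vinyloxiran-2-yl]-7-[2-(triethylsilyloxy)propan-2-yl]dodeca-3,9,11-trien-2-ol | C=C[C@@H]1O[C@]1(C)C[C@H](O)/C=C(\C)CC[C@@H](C(C)(C)O[Si](CC)(CC)CC)C/C=C(/C)C=C | intermediate
17 | (2S,3E,7R,9Z)-7-(2-hydroxypropan-2-yl)-4,10-dimethyl-1-[(2R,3S)-2-methyl-3-vinyloxiran-2-yl]dodeca-3,9,11-trien-2-ol | C=C[C@@H]1O[C@]1(C)C[C@H](O)/C=C(\C)CC[C@@H](C(C)(C)O)C/C=C(/C)C=C | intermediate
18 | diacetate of 17 (acetates on the C10 and C15 oxygens) | C=C[C@@H]1O[C@]1(C)C[C@H](OC(C)=O)/C=C(\C)CC[C@@H](C(C)(C)OC(C)=O)C/C=C(/C)C=C | intermediate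
19 | (1R,3Z,7S,8R,10S,11E)-7,8-epoxycembra-3,5,11-triene-10,15-diyl diacetate (C5=C6 geometry not controlled) | CC(=O)O[C@@H]1/C=C(\C)CC[C@@H](C(C)(C)OC(C)=O)C/C=C(/C)C=C[C@@H]2O[C@]2(C)C1 | intermediate
20 | (1R,3Z,7S,8R,10S,11E)-7,8-epoxycembra-3,11-diene-10,15-diyl diacetate | CC(=O)O[C@@H]1/C=C(\C)CC[C@@H](C(C)(C)OC(C)=O)C/C=C(/C)CC[C@@H]2O[C@]2(C)C1 | target

**Summary**

Total step count: 15. Longest linear sequence: 14 steps (steps 1 to 6 and 8 to 15).

**Steps most likely to fail**

Step 14 (ring-closing metathesis). The catalyst may be held as an unreactive vinyl-alkylidene at the conjugated diene terminus, or intermolecular metathesis may outrun closure of the 14-membered ring. The fallback is a ring-expanding Julia–Kocienski olefination without metathesis; it sets out from 7 and comes back at 19. Hydroxymethylation of the vinyl iodide of 7 with (tributylstannyl)methanol (Pd(PPh3)4, dioxane, 80 °C) should give the (Z)-allylic alcohol enal F1. The vinylogous aldol–lactonisation of step 8 would then give the hydroxy dihydropyranone F2, and the epoxidation of step 9 the epoxy lactone alcohol F3. Mitsunobu thioetherification with 1-phenyl-1H-tetrazole-5-thiol (PPh3, DIAD) would give the tetrazolyl sulfide F4, oxidation with (NH4)6Mo7O24 and H2O2 in EtOH the sulfone F5, and DIBAL-H at −78 °C the lactol sulfone F6. Slow addition of KHMDS to F6 in THF at high dilution (−78 °C to rt) should open the lactol to its aldehyde and close C5=C6 in the same operation, giving the macrocyclic dienol F7. Bu4NF would give the macrocyclic diol F8, and acetylation as in step 13 would give 19.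

Step 8 (vinylogous aldol–lactonisation). Facial discrimination may be low or addition slow with the hindered β,β-disubstituted enal, and the aldol adduct may fail to lactonise fully. The fallback replaces it by an aldol reaction followed by an intramolecular Horner–Wadsworth–Emmons ring closure; it sets out from 8 and comes back at 12. A catalytic asymmetric Mukaiyama aldol reaction of 8 with 2-(trimethylsilyloxy)propene (Ti(OiPr)4/BINOL catalyst, acidic work-up) should give the β-hydroxy methyl ketone F9. Esterification with diethylphosphonoacetic acid (DCC, DMAP) would give the phosphonoacetate F10, and LiCl with iPr2NEt in MeCN should close C7=C8 inside the six-membered ring to give 12.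

Step 3 (Stork–Zhao olefination). The thermally labile iodo ylide may decompose, Z selectivity may erode, or the ylide may attack the methyl ketone. The fallback builds the vinyl halide stepwise; it sets out from 4 and comes back at 5. Dibromo-olefination of the aldehyde (CBr4, PPh3, CH2Cl2, 0 °C; Corey–Fuchs first stage) should give the 1,1-dibromoalkene F11. Trans-selective Negishi monomethylation (MeZnCl, Pd(DPEphos)Cl2, THF) would give the (Z)-2-bromoalkene F12, and copper-catalysed bromide-to-iodide exchange (NaI, CuI, N,N'-dimethylethylenediamine, dioxane, 110 °C) with retention of geometry would give 5.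

**Further compounds**

F1 | step 14 | (2E,6R,8Z)-10-hydroxy-3,9-dimethyl-6-[2-(triethylsilyloxy)propan-2-yl]deca-2,8-dienal | O=C/C=C(\C)CC[C@@H](C(C)(C)O[Si](CC)(CC)CC)C/C=C(/C)CO
F2 | step 14 | (6S)-dihydropyranone as 12 with CH2OH in place of the terminal vinyl group | CC1=CC(=O)O[C@@H](C1)/C=C(\C)CC[C@@H](C(C)(C)O[Si](CC)(CC)CC)C/C=C(/C)CO
F3 | step 14 | epoxy lactone as 13 with CH2OH in place of the terminal vinyl group | O=C1[C@@H]2O[C@]2(C)C[C@H](O1)/C=C(\C)CC[C@@H](C(C)(C)O[Si](CC)(CC)CC)C/C=C(/C)CO
F4 | step 14 | 1-phenyl-1H-tetrazol-5-yl sulfide of F3 | O=C1[C@@H]2O[C@]2(C)C[C@H](O1)/C=C(\C)CC[C@@H](C(C)(C)O[Si](CC)(CC)CC)C/C=C(/C)CSc1nnnn1-c1ccccc1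
F5 | step 14 | 1-phenyl-1H-tetrazol-5-yl sulfone from F4 | O=C1[C@@H]2O[C@]2(C)C[C@H](O1)/C=C(\C)CC[C@@H](C(C)(C)O[Si](CC)(CC)CC)C/C=C(/C)CS(=O)(=O)c1nnnn1-c1ccccc1
F6 | step 14 | lactol sulfone from F5 (anomer mixture) | OC1[C@@H]2O[C@]2(C)C[C@H](O1)/C=C(\C)CC[C@@H](C(C)(C)O[Si](CC)(CC)CC)C/C=C(/C)CS(=O)(=O)c1nnnn1-c1ccccc1
F7 | step 14 | (1R,3Z,7S,8R,10S,11E)-7,8-epoxy-15-(triethylsilyloxy)cembra-3,5,11-trien-10-ol | O[C@@H]1/C=C(\C)CC[C@@H](C(C)(C)O[Si](CC)(CC)CC)C/C=C(/C)C=C[C@@H]2O[C@]2(C)C1
F8 | step 14 | (1R,3Z,7S,8R,10S,11E)-7,8-epoxycembra-3,5,11-triene-10,15-diol | O[C@@H]1/C=C(\C)CC[C@@H](C(C)(C)O)C/C=C(/C)C=C[C@@H]2O[C@]2(C)C1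
F9 | step 8 | (4S,5E,9R,11Z)-4-hydroxy-6,12-dimethyl-9-[2-(triethylsilyloxy)propan-2-yl]tetradeca-5,11,13-trien-2-one | CC(=O)C[C@H](O)/C=C(\C)CC[C@@H](C(C)(C)O[Si](CC)(CC)CC)C/C=C(/C)C=C
F10 | step 8 | diethylphosphonoacetate ester of F9 | CCOP(=O)(CC(=O)O[C@@H](CC(C)=O)/C=C(\C)CC[C@@H](C(C)(C)O[Si](CC)(CC)CC)C/C=C(/C)C=C)OCC
F11 | step 3 | (5R)-8,8-dibromo-5-[2-(triethylsilyloxy)propan-2-yl]oct-7-en-2-one | CC(=O)CC[C@@H](C(C)(C)O[Si](CC)(CC)CC)CC=C(Br)Br
F12 | step 3 | (5R,7Z)-8-bromo-5-[2-(triethylsilyloxy)propan-2-yl]non-7-en-2-one | CC(=O)CC[C@@H](C(C)(C)O[Si](CC)(CC)CC)C/C=C(/C)Br
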